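**Strategy.** Numbering: ring C1 (carbinol carbon), C2, C3, C4 (CMeCl), C5 (CHBr), C6; side chain C7–C11. The ring is read as a masked isoprene adduct: the trans C4–Cl/C5–Br pair is the retron of a C4=C5 alkene, and the C4 methyl lies 1,4 to the oxygenated quaternary C1. A Diels–Alder reaction of isoprene with a chiral, lactic acid-derived 5-methylene-1,3-dioxolan-4-one (an α-hydroxyacrylate equivalent) therefore forms C2–C3 and C6–C1 in one operation and sets C1. The C1 hydroxyl then relays its configuration to C4 and C5 by bromoetherification and chloride opening; a Weinreb ketone synthesis, methylenation and desilylation attach the (R)-configured side chain.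

Key step: step 3

Assumption: (R)-lactic acid, pivalaldehyde, isoprene and 5-bromo-2-methylpent-2-ene are taken as commercial, and each minor cis/trans or regioisomeric component is removed at the stage where it arises.

Step 1
Reactants: 1 (R)-lactic acid; 2 pivalaldehyde
Product: 3 (2R,5R)-2-tert-butyl-5-methyl-1,3-dioxolan-4-one
Conditions: TsOH·H2O (cat.), H2SO4 (cat.), pentane, reflux, Dean–Stark; recrystallisation (Et2O/pentane, −78 °C)
Reagents that add atoms: none
Why: Acid-catalysed acetalisation of the α-hydroxy acid, in which the lactic acid stereocentre steers the new acetal centre to the thermodynamically preferred cis isomer; this is crystallised to purity because its (2R) purity later becomes the enantiopurity of the dienophile.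

Step 2
Reactants: 3 (2R,5R)-2-tert-butyl-5-methyl-1,3-dioxolan-4-one
Product: 5 (2R)-2-tert-butyl-5-methylene-1,3-dioxolan-4-one, via bromo dioxolanone 4 (not isolated)
Conditions: NBS (1.05 equiv), AIBN (cat.), PhCF3, 80 °C; then Et3N (2.2 equiv), 0 °C to rt
Reagents that add atoms: none
Why: Wohl–Ziegler radical bromination at the captodative C5–H and E2 loss of HBr toward the methyl group should give the exocyclic alkene; the C5 stereocentre is deliberately destroyed while the (2R) acetal centre is untouched.

Step 3
Reactants: 5 (2R)-2-tert-butyl-5-methylene-1,3-dioxolan-4-one; 6 isoprene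
Product: 7 (2R,5S)-2-tert-butyl-8-methyl-1,3-dioxaspiro[4.5]dec-7-en-4-one
Conditions: 6 (8 equiv), BHT (cat.), toluene, sealed tube, 100 °C
Reagents that add atoms: none
Why: Concerted, asynchronous thermal [4+2] cycloaddition in which the exocyclic CH2 of 5 (future C2) bonds ahead to the isoprene terminus next to the methyl-bearing carbon (future C3), while the oxygenated carbon (future C1) bonds to the other terminus (future C6). The closest known reaction type is the auxiliary-controlled Diels–Alder reaction of 2-tert-butyl-5-methylene-1,3-dioxolan-4-ones with dienes. The cyclohexene ring closes by an intermolecular suprafacial [4π+2π] cycloaddition that also creates the spiro junction at C1. The new stereocentre C1 is controlled by the acetal stereocentre: the tert-butyl group shields one face of the planar, s-cis-locked dienophile, so the diene should add anti to it and give (5S). The step needs para regioselectivity, which rests on the match between the larger HOMO coefficient at the isoprene CH2 attached to the methyl-bearing carbon and the larger LUMO coefficient at the exocyclic CH2 of the α-oxyacrylate. Because both diene termini are unsubstituted no endo/exo isomers arise, and any meta-oriented adduct is removed by chromatography.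

Step 4
Reactants: 7 (2R,5S)-2-tert-butyl-8-methyl-1,3-dioxaspiro[4.5]dec-7-en-4-one
Product: 8 methyl (S)-1-hydroxy-4-methylcyclohex-3-ene-1-carboxylate
Conditions: K2CO3 (0.2 equiv), MeOH, 0 °C to rt
Reagents that add atoms: methanol, CO
Why: Base-catalysed methanolysis of the acylal-type lactone, in which methoxide opens the carbonyl and the hemiacetal alkoxide expels pivalaldehyde, should free the tertiary hydroxyl without touching the C1 stereocentre.

Step 5
Reactants: 8 methyl (S)-1-hydroxy-4-methylcyclohex-3-ene-1-carboxylate
Product: 10 methyl (1S,3R,4R)-3-bromo-4-chloro-1-hydroxy-4-methylcyclohexane-1-carboxylate, via bridged bromo ether 9 (not isolated)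
Conditions: NBS (1.05 equiv), CH2Cl2, 0 °C, dark; then TiCl4 (2.5 equiv), −78 to −40 °C; aq. NaHCO3
Reagents that add atoms: N-bromosuccinimide, O=C1CCC(=O)N1Br; titanium tetrachloride, Cl[Ti](Cl)(Cl)Cl
Why: Bromonium formation is reversible and only the bromonium ion anti to the C1 hydroxyl can be captured transannularly at the tertiary C4 (Markovnikov bromoetherification, as in the conversion of terpinen-4-ol to 2-bromo-1,4-cineole), which fixes Br on C5 trans to the C1–O bond; TiCl4, chelated by the α-alkoxy ester, then ionises the C4–O bond with help from the antiperiplanar bromine and chloride opens the bromonium ion at C4 anti to Br (Lewis-acid ether cleavage with neighbouring-group participation), so Cl should end up cis to the hydroxyl with net retention at C4.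

Step 6
Reactants: 10 methyl (1S,3R,4R)-3-bromo-4-chloro-1-hydroxy-4-methylcyclohexane-1-carboxylate
Product: 11 (1S,3R,4R)-3-bromo-4-chloro-1-hydroxy-N-methoxy-N,4-dimethylcyclohexane-1-carboxamide
Conditions: MeNH(OMe)·HCl (3 equiv), iPrMgCl (6.5 equiv), THF, −20 to 0 °C
Reagents that add atoms: N,O-dimethylhydroxylamine hydrochloride, CNOC.Cl
Why: Aminolysis of the ester by the chloromagnesium amide of N,O-dimethylhydroxylamine (Weinreb amide formation), assisted by the neighbouring magnesium alkoxide; no stereocentre is involved and the cold, weakly basic medium should spare both halides.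

Step 7
Reactants: 12 5-bromo-2-methylpent-2-ene
Product: 13 (R)-3-(2-bromoethyl)-2,2-dimethyloxirane
Conditions: 1,2:4,5-di-O-isopropylidene-β-D-erythro-2,3-hexodiulo-2,6-pyranose (0.3 equiv), KHSO5 (as Oxone, 2KHSO5·KHSO4·K2SO4), K2CO3, Bu4NHSO4 (cat.), MeCN/CH2(OMe)2/aq. Na2B4O7 buffer, 0 °C
Reagents that add atoms: potassium peroxymonosulfate, [K+].[O-]S(=O)(=O)OO
Why: Shi epoxidation, in which the chiral dioxirane transfers oxygen through a spiro transition state to one face of the trisubstituted alkene; for 2-methyl-2-alkenes the D-fructose-derived ketone should set the (R) configuration at the CH carbon.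

Step 8
Reactants: 13 (R)-3-(2-bromoethyl)-2,2-dimethyloxirane
Product: 14 (R)-5-bromo-2-methylpent-1-en-3-ol
Conditions: diethylaluminium 2,2,6,6-tetramethylpiperidide (3 equiv, from lithium 2,2,6,6-tetramethylpiperidide and Et2AlCl), toluene, 0 °C; aq. potassium sodium tartrate
Reagents that add atoms: none
Why: Epoxide to allylic alcohol rearrangement with a bulky aluminium amide: syn β-elimination by abstraction of a methyl proton cleaves the tertiary C–O bond, so the C–O bond at the stereocentre is never broken and (R) is retained.

Step 9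
Reactants: 14 (R)-5-bromo-2-methylpent-1-en-3-ol
Product: 15 (R)-[(5-bromo-2-methylpent-1-en-3-yl)oxy](tert-butyl)dimethylsilane
Conditions: TBSOTf (1.2 equiv), 2,6-lutidine (1.5 equiv), CH2Cl2, −78 °C
Reagents that add atoms: tert-butyldimethylsilyl trifluoromethanesulfonate, CC(C)(C)[Si](C)(C)OS(=O)(=O)C(F)(F)F
Why: Fast silylation of the secondary allylic alcohol with a silyl triflate and a hindered base, chosen so that no nucleophile is present that could alkylate at the primary bromide.

Step 10
Reactants: 11 (1S,3R,4R)-3-bromo-4-chloro-1-hydroxy-N-methoxy-N,4-dimethylcyclohexane-1-carboxamide; 15 (R)-[(5-bromo-2-methylpent-1-en-3-yl)oxy](tert-butyl)dimethylsilane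
Product: 17 (4R)-1-[(1S,3R,4R)-3-bromo-4-chloro-1-hydroxy-4-methylcyclohexyl]-4-[(tert-butyldimethylsilyl)oxy]-5-methylhex-5-en-1-one, via Grignard reagent 16 (not isolated)
Conditions: 15 (1.6 equiv), Mg, THF, 40 °C; 11, t-BuMgCl (1.0 equiv), THF, −40 °C; then 16, −40 to 0 °C; aq. NH4Cl
Reagents that add atoms: none
Why: Weinreb ketone synthesis: t-BuMgCl first masks the tertiary hydroxyl as its magnesium alkoxide, the primary Grignard reagent adds once to the amide and the chelated tetrahedral intermediate survives until the quench, while the unactivated secondary bromide and tertiary chloride should not react with Grignard reagents at this temperature.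

Step 11
Reactants: 17 (4R)-1-[(1S,3R,4R)-3-bromo-4-chloro-1-hydroxy-4-methylcyclohexyl]-4-[(tert-butyldimethylsilyl)oxy]-5-methylhex-5-en-1-one
Product: 18 (1S,3R,4R)-3-bromo-1-[(5R)-5-[(tert-butyldimethylsilyl)oxy]-6-methylhepta-1,6-dien-2-yl]-4-chloro-4-methylcyclohexan-1-ol
Conditions: Ph3PCH3Br (4 equiv), KOtBu (3.8 equiv), THF, 0 °C to rt
Reagents that add atoms: methyltriphenylphosphonium bromide, C[P+](c1ccccc1)(c1ccccc1)c1ccccc1.[Br-]
Why: Wittig methylenation with excess non-stabilised ylide (one equivalent is consumed by the hydroxyl); in the preferred chair the C5 bromide is equatorial and has no antiperiplanar hydrogen, which should disfavour E2 loss of HBr.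

Step 12
Reactants: 18 (1S,3R,4R)-3-bromo-1-[(5R)-5-[(tert-butyldimethylsilyl)oxy]-6-methylhepta-1,6-dien-2-yl]-4-chloro-4-methylcyclohexan-1-ol
Product: 19 (1S,3R,4R)-3-bromo-4-chloro-1-[(5R)-5-hydroxy-6-methylhepta-1,6-dien-2-yl]-4-methylcyclohexan-1-ol
Conditions: HF·pyridine, pyridine, THF, 0 °C to rt
Reagents that add atoms: none
Why: Fluoride-driven cleavage of the secondary allylic silyl ether under pyridine-buffered conditions that should leave the secondary bromide, the tertiary chloride and the tertiary allylic alcohol intact.

**Compound list**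

1 | (R)-lactic acid | C[C@@H](O)C(=O)O | starting material
2 | pivalaldehyde | CC(C)(C)C=O | starting material
3 | (2R,5R)-2-tert-butyl-5-methyl-1,3-dioxolan-4-one | C[C@H]1O[C@@H](C(C)(C)C)OC1=O | intermediate
4 | (2S,5S)-5-bromo-2-tert-butyl-5-methyl-1,3-dioxolan-4-one | C[C@@]1(Br)O[C@@H](C(C)(C)C)OC1=O | intermediate
5 | (2R)-2-tert-butyl-5-methylene-1,3-dioxolan-4-one | C=C1O[C@@H](C(C)(C)C)OC1=O | intermediate
6 | isoprene | C=CC(C)=C | starting material
7 | (2R,5S)-2-tert-butyl-8-methyl-1,3-dioxaspiro[4.5]dec-7-en-4-one | CC1=CC[C@]2(CC1)O[C@@H](C(C)(C)C)OC2=O | intermediate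
8 | methyl (S)-1-hydroxy-4-methylcyclohex-3-ene-1-carboxylate | COC(=O)[C@]1(O)CCC(C)=CC1 | intermediate
9 | methyl (1S,3R,4R)-3-bromo-4-methyl-7-oxabicyclo[2.2.1]heptane-1-carboxylate | COC(=O)[C@@]12CC[C@@](C)(O1)[C@H](Br)C2 | intermediate
10 | methyl (1S,3R,4R)-3-bromo-4-chloro-1-hydroxy-4-methylcyclohexane-1-carboxylate | COC(=O)[C@]1(O)CC[C@@](C)(Cl)[C@H](Br)C1 | intermediate
11 | (1S,3R,4R)-3-bromo-4-chloro-1-hydroxy-N-methoxy-N,4-dimethylcyclohexane-1-carboxamide | CON(C)C(=O)[C@]1(O)CC[C@@](C)(Cl)[C@H](Br)C1 | intermediate
12 | 5-bromo-2-methylpent-2-ene | CC(C)=CCCBr | starting material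
13 | (R)-3-(2-bromoethyl)-2,2-dimethyloxirane | CC1(C)O[C@@H]1CCBr | intermediate
14 | (R)-5-bromo-2-methylpent-1-en-3-ol | C=C(C)[C@H](O)CCBr | intermediate
15 | (R)-[(5-bromo-2-methylpent-1-en-3-yl)oxy](tert-butyl)dimethylsilane | C=C(C)[C@H](O[Si](C)(C)C(C)(C)C)CCBr | intermediate
16 | [(3R)-3-[(tert-butyldimethylsilyl)oxy]-4-methylpent-4-en-1-yl]magnesium bromide | C=C(C)[C@H](O[Si](C)(C)C(C)(C)C)CC[Mg]Br | intermediate
17 | (4R)-1-[(1S,3R,4R)-3-bromo-4-chloro-1-hydroxy-4-methylcyclohexyl]-4-[(tert-butyldimethylsilyl)oxy]-5-methylhex-5-en-1-one | C=C(C)[C@H](O[Si](C)(C)C(C)(C)C)CCC(=O)[C@]1(O)CC[C@@](C)(Cl)[C@H](Br)C1 | intermediate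
18 | (1S,3R,4R)-3-bromo-1-[(5R)-5-[(tert-butyldimethylsilyl)oxy]-6-methylhepta-1,6-dien-2-yl]-4-chloro-4-methylcyclohexan-1-ol | C=C(C)[C@H](O[Si](C)(C)C(C)(C)C)CCC(=C)[C@]1(O)CC[C@@](C)(Cl)[C@H](Br)C1 | intermediate
19 | (1S,3R,4R)-3-bromo-4-chloro-1-[(5R)-5-hydroxy-6-methylhepta-1,6-dien-2-yl]-4-methylcyclohexan-1-ol | C=C(C)[C@H](O)CCC(=C)[C@]1(O)CC[C@@](C)(Cl)[C@H](Br)C1 | target

**Totals.** Total step count: 12. Longest linear sequence: 9 steps (steps 1–6 and 10–12); steps 7–9 make the side-chain fragment.

**Steps most likely to fail**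

Step 3. The process at risk is the orientation of the cycloaddition: the 2-methyl group of isoprene directs only weakly, so the meta-oriented adduct can form beside 7, and at the temperature needed the dienophile can polymerise faster than it adds. The fallback sets out from compound 6 and comes back at compound 8. Commercial 2,2-dimethyl-1,3-dioxan-5-one is O-acylated (cyclohexanecarbonyl chloride, Et3N, DMAP) to the enol ester 2,2-dimethyl-4H-1,3-dioxin-5-yl cyclohexanecarboxylate F1. Heating F1 in toluene expels acetone by a retro-hetero-Diels–Alder reaction and gives 2-(cyclohexanecarbonyloxy)prop-2-enal F2. An iminium-catalysed Diels–Alder reaction of F2 with 6 (salt of 1,1′-binaphthyl-2,2′-diamine with Tf2NH, that antipode of the diamine which delivers the S adduct, EtCN, low temperature) should give (S)-1-formyl-4-methylcyclohex-3-en-1-yl cyclohexanecarboxylate F3, since the strongly polarised iminium ion enforces para orientation. Oxidative esterification with I2 and KOH in MeOH, with methanolysis of the acyl group in the same pot, then returns 8.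

Step 5. The process at risk is the second stage: after ionisation of the C4–O bond the C1 titanium alkoxide can re-close onto C4, or the tertiary cation can lose a proton instead of taking up chloride. The fallback sets out from compound 8 and comes back at compound 10. The NBS stage is run alone and 9 is isolated. Acylative ether cleavage with AcCl and catalytic ZnCl2 (CH2Cl2, 0 °C) traps the departing oxygen irreversibly as an acetate while chloride opens the bromonium ion, which should give methyl (1S,3R,4R)-1-acetoxy-3-bromo-4-chloro-4-methylcyclohexane-1-carboxylate F4. Methanolysis of the tertiary acetate (K2CO3, MeOH, rt) then gives 10.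

Step 11. The process at risk is slow ylide addition to the hindered, alkoxide-bearing ketone, which leaves the basic medium time for α-ketol ring expansion or dehydrohalogenation. The fallback sets out from compound 17 and comes back at compound 19. The weakly basic organocerium reagent from Me3SiCH2Li and CeCl3 (THF, −78 °C) adds to the ketone to give the β-hydroxysilane (5R)-2-[(1S,3R,4R)-3-bromo-4-chloro-1-hydroxy-4-methylcyclohexyl]-5-[(tert-butyldimethylsilyl)oxy]-6-methyl-1-(trimethylsilyl)hept-6-en-2-ol F5, as a mixture of epimers at the new carbinol. Aqueous HF in MeCN then effects the acid-mediated Peterson elimination and removes the silyl ether in the same operation, giving 19 directly.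

**Further compounds**

F1 | step 3 | 2,2-dimethyl-4H-1,3-dioxin-5-yl cyclohexanecarboxylate | CC1(C)OCC(OC(=O)C2CCCCC2)=CO1
F2 | step 3 | 2-(cyclohexanecarbonyloxy)prop-2-enal | C=C(OC(=O)C1CCCCC1)C=O
F3 | step 3 | (S)-1-formyl-4-methylcyclohex-3-en-1-yl cyclohexanecarboxylate | O=C[C@]1(OC(=O)C2CCCCC2)CCC(C)=CC1
F4 | step 5 | methyl (1S,3R,4R)-1-acetoxy-3-bromo-4-chloro-4-methylcyclohexane-1-carboxylate | COC(=O)[C@]1(OC(C)=O)CC[C@@](C)(Cl)[C@H](Br)C1
F5 | step 11 | (5R)-2-[(1S,3R,4R)-3-bromo-4-chloro-1-hydroxy-4-methylcyclohexyl]-5-[(tert-butyldimethylsilyl)oxy]-6-methyl-1-(trimethylsilyl)hept-6-en-2-ol | C=C(C)[C@H](O[Si](C)(C)C(C)(C)C)CCC(O)(C[Si](C)(C)C)[C@]1(O)CC[C@@](C)(Cl)[C@H](Br)C1
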